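**Retrosynthetic overview**
- The target is the 6,8''-linked dimer of acacetin (agathisflavone 4',4'''-dimethyl ether). Both flavone units are bought ready-made as acacetin, so no ring is formed in the route.
- Last disconnection: four O-benzyl groups, removed by hydrogenolysis, which leaves the two 4'-OMe groups alone.
- Key disconnection: the C6–C8'' biaryl bond, made by Suzuki–Miyaura coupling of a 6-iodoflavone with a flavone 8-boronate.
- 6-Iodide: iodination ortho to the free, chelated 5-OH of 7-O-benzylacacetin, then 5-O-benzylation.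
- 8-Boronate: iodination of 5,7-di-O-benzylacacetin at C8, then palladium-catalysed borylation.

Assumption: the SMILES has no stereocentre and no descriptor for the C6–C8'' axis, so the compound is made without control of axial configuration.

**Step 1**
Reactants: 1 acacetin; 2 benzyl bromide
Product: 3 7-(benzyloxy)-5-hydroxy-2-(4-methoxyphenyl)-4H-chromen-4-one (7-O-benzylacacetin)
Conditions: BnBr (1.1 equiv), K2CO3, DMF, rt
Reagents that add atoms: benzyl bromide, BrCc1ccccc1
Why: Williamson ether synthesis in which the acidic 7-OH is alkylated selectively because the 5-OH is locked in a hydrogen bond to the C4 carbonyl; no stereocentre is formed.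

**Step 2**
Reactants: 3 7-O-benzylacacetin; 4 benzyltrimethylammonium dichloroiodate
Product: 5 7-(benzyloxy)-5-hydroxy-6-iodo-2-(4-methoxyphenyl)-4H-chromen-4-one
Conditions: BnMe3N+ ICl2− (1.1 equiv), CaCO3, CH2Cl2/MeOH, rt
Reagents that add atoms: benzyltrimethylammonium dichloroiodate, C[N+](C)(C)Cc1ccccc1.Cl[I-]Cl
Why: Electrophilic aromatic iodination in which the free chelated 5-OH directs the mild ICl2− reagent to its ortho position C6 rather than C8, while CaCO3 takes up the HCl.

**Step 3**
Reactants: 5 7-(benzyloxy)-5-hydroxy-6-iodo-2-(4-methoxyphenyl)-4H-chromen-4-one; 2 benzyl bromide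
Product: 6 5,7-bis(benzyloxy)-6-iodo-2-(4-methoxyphenyl)-4H-chromen-4-one
Conditions: BnBr (1.5 equiv), K2CO3, DMF, 60 °C
Reagents that add atoms: benzyl bromide, BrCc1ccccc1
Why: Williamson O-benzylation under more forcing conditions breaks the 5-OH chelate and caps the last phenol, so the aryl iodide enters the coupling without an acidic proton.

**Step 4**
Reactants: 1 acacetin; 2 benzyl bromide
Product: 7 5,7-bis(benzyloxy)-2-(4-methoxyphenyl)-4H-chromen-4-one (5,7-di-O-benzylacacetin)
Conditions: BnBr (3 equiv), K2CO3 (4 equiv), DMF, 80 °C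
Reagents that add atoms: benzyl bromide, BrCc1ccccc1
Why: Double Williamson ether synthesis in which excess benzyl bromide and heat alkylate first the 7-OH and then the chelated 5-OH.

**Step 5**
Reactants: 7 5,7-di-O-benzylacacetin; 8 N-iodosuccinimide
Product: 9 5,7-bis(benzyloxy)-8-iodo-2-(4-methoxyphenyl)-4H-chromen-4-one
Conditions: NIS (1.1 equiv), TFA (cat.), MeCN, rt, dark
Reagents that add atoms: N-iodosuccinimide, O=C1CCC(=O)N1I
Why: Electrophilic aromatic iodination which, with the 5-OH etherified and its ortho-directing chelate gone, goes to C8 (flanked by one benzyloxy group and the ring oxygen) rather than C6 (between two benzyloxy groups).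

**Step 6**
Reactants: 9 5,7-bis(benzyloxy)-8-iodo-2-(4-methoxyphenyl)-4H-chromen-4-one; 10 pinacolborane
Product: 11 5,7-bis(benzyloxy)-2-(4-methoxyphenyl)-8-(4,4,5,5-tetramethyl-1,3,2-dioxaborolan-2-yl)-4H-chromen-4-one
Conditions: HBpin (3 equiv), PdCl2(MeCN)2 (3 mol %), SPhos (12 mol %), Et3N (4 equiv), 1,4-dioxane, 80 °C
Reagents that add atoms: pinacolborane, CC1(C)OBOC1(C)C
Why: Palladium-catalysed Masuda-type borylation of an aryl iodide with pinacolborane, where the bulky, electron-rich ligand SPhos (2-dicyclohexylphosphino-2',6'-dimethoxybiphenyl) allows C–B bond formation at the doubly ortho-substituted carbon and the flavone carbonyl is inert to HBpin.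

**Step 7**
Reactants: 6 5,7-bis(benzyloxy)-6-iodo-2-(4-methoxyphenyl)-4H-chromen-4-one; 11 the 8-boronate (1.5 equiv)
Product: 12 5,7,5'',7''-tetrakis(benzyloxy)-4',4'''-dimethoxy-6,8''-biflavone
Conditions: Pd(OAc)2 (10 mol %), SPhos (20 mol %), K3PO4 (3 equiv), toluene/H2O 10:1, 100 °C
Reagents that add atoms: none
Why: Suzuki–Miyaura cross-coupling with SPhos-ligated zerovalent palladium, the usual system for tetra-ortho-substituted biaryls, helped here by all four ortho groups being oxygen substituents; the C6–C8'' axis forms without stereocontrol, which the target does not require.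

**Step 8**
Reactants: 12 5,7,5'',7''-tetrakis(benzyloxy)-4',4'''-dimethoxy-6,8''-biflavone
Product: 13 5,7,5'',7''-tetrahydroxy-4',4'''-dimethoxy-6,8''-biflavone (target, CNP0226117.0)
Conditions: H2 (1 atm), 10% Pd/C, THF/MeOH 1:1, rt
Reagents that add atoms: none
Why: Catalytic hydrogenolysis cleaves the four benzyl aryl ethers, while the two anisyl methyl ethers and the flavone C2=C3 bonds (vinylogous esters) survive at 1 atm and rt.

**Compound list**
1 | acacetin, 5,7-dihydroxy-2-(4-methoxyphenyl)-4H-chromen-4-one | COc1ccc(-c2cc(=O)c3c(O)cc(O)cc3o2)cc1 | starting material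
2 | benzyl bromide | BrCc1ccccc1 | starting material
3 | 7-(benzyloxy)-5-hydroxy-2-(4-methoxyphenyl)-4H-chromen-4-one | COc1ccc(-c2cc(=O)c3c(O)cc(OCc4ccccc4)cc3o2)cc1 | intermediate
4 | benzyltrimethylammonium dichloroiodate | C[N+](C)(C)Cc1ccccc1.Cl[I-]Cl | starting material
5 | 7-(benzyloxy)-5-hydroxy-6-iodo-2-(4-methoxyphenyl)-4H-chromen-4-one | COc1ccc(-c2cc(=O)c3c(O)c(I)c(OCc4ccccc4)cc3o2)cc1 | intermediate
6 | 5,7-bis(benzyloxy)-6-iodo-2-(4-methoxyphenyl)-4H-chromen-4-one | COc1ccc(-c2cc(=O)c3c(OCc4ccccc4)c(I)c(OCc4ccccc4)cc3o2)cc1 | intermediate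
7 | 5,7-bis(benzyloxy)-2-(4-methoxyphenyl)-4H-chromen-4-one | COc1ccc(-c2cc(=O)c3c(OCc4ccccc4)cc(OCc4ccccc4)cc3o2)cc1 | intermediate
8 | N-iodosuccinimide | O=C1CCC(=O)N1I | starting material
9 | 5,7-bis(benzyloxy)-8-iodo-2-(4-methoxyphenyl)-4H-chromen-4-one | COc1ccc(-c2cc(=O)c3c(OCc4ccccc4)cc(OCc4ccccc4)c(I)c3o2)cc1 | intermediate
10 | pinacolborane, 4,4,5,5-tetramethyl-1,3,2-dioxaborolane | CC1(C)OBOC1(C)C | starting material
11 | 5,7-bis(benzyloxy)-2-(4-methoxyphenyl)-8-(4,4,5,5-tetramethyl-1,3,2-dioxaborolan-2-yl)-4H-chromen-4-one | COc1ccc(-c2cc(=O)c3c(OCc4ccccc4)cc(OCc4ccccc4)c(B4OC(C)(C)C(C)(C)O4)c3o2)cc1 | intermediate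
12 | 5,7-bis(benzyloxy)-6-[5,7-bis(benzyloxy)-2-(4-methoxyphenyl)-4-oxo-4H-chromen-8-yl]-2-(4-methoxyphenyl)-4H-chromen-4-one | COc1ccc(-c2cc(=O)c3c(OCc7ccccc7)c(-c4c(OCc7ccccc7)cc(OCc7ccccc7)c5c(=O)cc(-c6ccc(OC)cc6)oc45)c(OCc7ccccc7)cc3o2)cc1 | intermediate
13 | 5,7-dihydroxy-6-[5,7-dihydroxy-2-(4-methoxyphenyl)-4-oxo-4H-chromen-8-yl]-2-(4-methoxyphenyl)-4H-chromen-4-one (no stereocentre) | COc1ccc(-c2cc(=O)c3c(O)c(-c4c(O)cc(O)c5c(=O)cc(-c6ccc(OC)cc6)oc45)c(O)cc3o2)cc1 | target

**Totals**
Total step count: 8.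
Longest linear sequence: 5 steps (1 → 3 → 5 → 6 → 12 → 13, or 1 → 7 → 9 → 11 → 12 → 13).

**Three steps most likely to fail**

Step 7 (Suzuki coupling to a biaryl with four ortho oxygen substituents). The doubly ortho-oxygenated boronate 11 can lose boron under aqueous base faster than it transmetalates at the crowded centre. The fallback sets out from 9, with 6 as partner, and comes back to the route at 12. Zinc insertion (Zn dust, LiCl, THF, 50 °C) into the carbon–iodine bond of 9 gives [5,7-bis(benzyloxy)-2-(4-methoxyphenyl)-4-oxo-4H-chromen-8-yl]zinc iodide F1, which is not isolated. Negishi coupling of this with 6 (Pd(OAc)2, SPhos, THF/NMP, 70 °C) gives 12. The organozinc tolerates the flavone carbonyl, needs no aqueous base, and transmetalates readily at hindered carbons.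

Step 6 (borylation at the doubly ortho-substituted C8). Hydrodeiodination of 9 back to 7 can outrun C–B bond formation. The fallback sets out from 6 and comes back to the route at 12, with the roles of the two halves exchanged. Iodide 6 is borylated (HBpin, PdCl2(MeCN)2, SPhos, Et3N, dioxane, 80 °C) to 5,7-bis(benzyloxy)-2-(4-methoxyphenyl)-6-(4,4,5,5-tetramethyl-1,3,2-dioxaborolan-2-yl)-4H-chromen-4-one F2. This is coupled with iodide 9 (Pd(OAc)2, SPhos, K3PO4, toluene/H2O, 100 °C) to give 12. In this pairing 9 only has to undergo oxidative addition. The weakness is that the iodide of 6 is at least as hindered as that of 9, so this borylation may fail for the same reason.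

Step 3 (benzylation of the chelated 5-OH wedged between the C4 carbonyl and the iodine). The reaction may stall, or need conditions that cost the iodide. The fallback sets out from 5 and comes back to the route at 13, leaving out the protection. Free phenol 5 is coupled directly with boronate 11 (Pd(OAc)2, SPhos, K3PO4 4 equiv, toluene/H2O, 100 °C) to give 7,5'',7''-tris(benzyloxy)-5-hydroxy-4',4'''-dimethoxy-6,8''-biflavone F3. Its three benzyl ethers are then hydrogenolysed (H2, 10% Pd/C, THF/MeOH, rt) to 13. This variant also lowers the steric load at the electrophile and is one step shorter.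

**Further compounds**
F1 | step 7 | [5,7-bis(benzyloxy)-2-(4-methoxyphenyl)-4-oxo-4H-chromen-8-yl]zinc iodide | COc1ccc(-c2cc(=O)c3c(OCc4ccccc4)cc(OCc4ccccc4)c([Zn]I)c3o2)cc1
F2 | step 6 | 5,7-bis(benzyloxy)-2-(4-methoxyphenyl)-6-(4,4,5,5-tetramethyl-1,3,2-dioxaborolan-2-yl)-4H-chromen-4-one | COc1ccc(-c2cc(=O)c3c(OCc4ccccc4)c(B4OC(C)(C)C(C)(C)O4)c(OCc4ccccc4)cc3o2)cc1
F3 | step 3 | 7-(benzyloxy)-6-[5,7-bis(benzyloxy)-2-(4-methoxyphenyl)-4-oxo-4H-chromen-8-yl]-5-hydroxy-2-(4-methoxyphenyl)-4H-chromen-4-one | COc1ccc(-c2cc(=O)c3c(O)c(-c4c(OCc7ccccc7)cc(OCc7ccccc7)c5c(=O)cc(-c6ccc(OC)cc6)oc45)c(OCc7ccccc7)cc3o2)cc1
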